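**Plan**
- Locants used throughout: C3 = CH(Et), C4 = ketone, C5–C8 = (CH2)4, N9, C10 = lactam C=O, C11 = C–OH, C12, C13 = N–CH, C14–C17/O18 = side lactone, C19 = ring-fusion CH, C20 = ring-fusion OCH, O21, C22 = fused-lactone C=O, C23 = CHMe.
- Enabling feature: the lactone carbonyl C22 and the lactam carbonyl C10 are 1,5-related through C23–C19–C11, and C11 (α to C10) carries OH. This is the retron of a Michael addition C23→C19 whose enolate is then hydroxylated. The C4 oxygen and C10 can be tied into a temporary seven-membered lactone that forces the cis ring fusion.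
- Cuts: C13–C14 (vinylogous Mannich), N9–C13 and N9–C10 (ring expansion of the temporary lactone by the tethered amine), C19–C23 with C11–O (key step), C11=C19 (metathesis), the C4–O–C10 ester, C4–C5 and C3–C20 (aldol).
- Forward order: acyclic C19…C8 chain → seven-membered unsaturated lactone → fused γ-butyrolactone (key step) → eleven-membered lactam with bridging pyrrolidinone by ring expansion → butenolide → saturated side lactone.
- Stereochemistry: C3 and C20 from an Evans syn aldol; temporary C4 from an Evans–Tishchenko reduction; C19, C23 and C11 relayed from C20 in the key step; C13 from the bridged bicycle and C14 from the threo preference of the Mannich addition; C16 from hydrogenation.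

Key step: step 10

Remark: compound 1 is taken as a purchasable reagent. The C13 epimers of 20 and 21 need not be separated, because both ionise to the same N-acyliminium ion 24; the epimer drawn has OEt cis to the C11 hydroxyl.

**Step 1**
Reactants: 1 (4S)-4-benzyl-3-butanoyl-1,3-oxazolidin-2-one; 2 acrolein
Product: 3 (4S)-4-benzyl-3-[(2S,3R)-2-ethyl-3-hydroxypent-4-enoyl]-1,3-oxazolidin-2-one
Conditions: Bu2BOTf, i-Pr2NEt, CH2Cl2, −78 → 0 °C; then pH 7 buffer, MeOH, H2O2
Reagents that add atoms: none
Why: Evans syn aldol through the Z boron enolate and a chair transition state; the (S)-benzyl auxiliary shields one enolate face and fixes C3 and C20 in the target configuration (2,3-syn).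

**Step 2**
Reactants: 3 aldol adduct
Product: 4 (2S,3R)-2-ethyl-3-hydroxy-N-methoxy-N-methylpent-4-enamide
Conditions: MeNH(OMe)·HCl, AlMe3, CH2Cl2, −20 → 0 °C
Reagents that add atoms: N,O-dimethylhydroxylamine hydrochloride, CNOC.Cl
Why: aluminium amide transamidation of a β-hydroxy imide (Weinreb amide formation), in which the free hydroxyl directs attack to the exocyclic carbonyl and C3 is not touched.

**Step 3**
Reactants: 4 Weinreb amide
Product: 5 (3R,4S)-9-chloro-4-ethyl-3-hydroxynon-1-en-5-one
Conditions: ClCH2CH2CH2CH2MgBr (from 1-bromo-4-chlorobutane, Mg, THF), THF, −20 → 0 °C; cold aq. NH4Cl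
Reagents that add atoms: 4-chlorobutylmagnesium bromide, ClCCCC[Mg]Br (made in the flask from 1-bromo-4-chlorobutane, ClCCCCBr, and Mg)
Why: Grignard addition to a Weinreb amide stops at the ketone through the chelated tetrahedral adduct; one extra equivalent is consumed by the hydroxyl, and the cold buffered quench protects the C3 centre.

**Step 4**
Reactants: 5 β-hydroxy ketone; 6 propanal
Product: 7 (3R,4R,5R)-9-chloro-4-ethyl-5-hydroxynon-1-en-3-yl propanoate
Conditions: SmI2 (0.3 equiv), propanal (6 equiv), THF, −10 °C
Reagents that add atoms: none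
Why: Evans–Tishchenko reduction, in which the samarium-bound hemiacetal of propanal on the C20 hydroxyl delivers hydride intramolecularly to the C4 ketone (1,3-anti), so that C20 emerges as the propanoate needed for the key step and C4 as the only free hydroxyl.

**Step 5**
Reactants: 8 diethyl malonate; 9 2-bromo-1,1-diethoxyethane
Product: 10 diethyl 2-(2,2-diethoxyethyl)propanedioate
Conditions: NaOEt, NaI (cat.), EtOH, reflux
Reagents that add atoms: none
Why: malonic ester alkylation, an SN2 displacement of the primary bromide helped by iodide catalysis.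

**Step 6**
Reactants: 10 malonate
Product: 11 2-(2,2-diethoxyethyl)propanedioic acid
Conditions: KOH, EtOH–H2O, rt; then cold aq. HCl to pH 3
Reagents that add atoms: potassium hydroxide, [K+].[OH-]
Why: saponification of both esters; the acetal is inert to base and should survive the brief cold acidification.

**Step 7**
Reactants: 11 malonic acid
Product: 12 4,4-diethoxy-2-methylidenebutanoic acid
Conditions: (CH2O)n, Et2NH, EtOAc, reflux
Reagents that add atoms: paraformaldehyde (as formaldehyde), C=O
Why: Mannich-type decarboxylative methylenation of a monosubstituted malonic acid gives the 2-substituted acrylic acid.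

**Step 8**
Reactants: 7 hydroxy propanoate; 12 acrylic acid
Product: 13 (3R,4R,5R)-9-chloro-4-ethyl-3-(propanoyloxy)non-1-en-5-yl 4,4-diethoxy-2-methylidenebutanoate
Conditions: DCC, DMAP (cat.), CH2Cl2, 0 °C → rt
Reagents that add atoms: none
Why: Steglich esterification of the only free hydroxyl (C4–OH) joins C10 to the C4 oxygen.

**Step 9**
Reactants: 13 diene diester
Product: 14 seven-membered α,β-unsaturated lactone (6,7-dihydro-5H-oxepin-2-one) with 3-(2,2-diethoxyethyl), 5-propanoyloxy, 6-ethyl and 7-(4-chlorobutyl) groups (5,6-trans and 6,7-trans)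
Conditions: second-generation Hoveyda–Grubbs catalyst, RuCl2(=CH-C6H4-2-OiPr)(SIMes), 10 mol%, 1,4-benzoquinone, toluene, 0.005 M, 80 °C
Reagents that add atoms: none
Why: ring-closing metathesis between the only two alkenes, initiating at the vinyl group and closing on the 1,1-disubstituted acrylate, gives the C11=C19 bond in a ring that can only hold a cis double bond; loss of ethene drives it.

**Step 10**
Reactants: 14 unsaturated lactone
Product: 17 cis-fused bis-lactone carrying C11–OH (γ-butyrolactone O21–C22–C23–C19–C20 fused to the seven-membered lactone; C11 with OH and CH2CH(OEt)2; C4 with 4-chlorobutyl), via propanoate potassium enolate 15 (not isolated), via bicyclic lactone potassium enolate 16 (not isolated)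
Conditions: KN(SiMe3)2 (1.05 equiv), THF, −78 °C (14 added to the base), −78 → −50 °C; then 2-(benzenesulfonyl)-3-phenyloxaziridine, −78 °C; aq. NH4Cl
Reagents that add atoms: 2-(benzenesulfonyl)-3-phenyloxaziridine, O=S(=O)(c1ccccc1)N1OC1c1ccccc1
Why: Proposed new method: KN(SiMe3)2 removes a proton from the propanoate CH2, the potassium enolate attacks through C23 the β-carbon C19 of the unsaturated seven-membered lactone, and the resulting tetrasubstituted lactone enolate (C10/C11) is hydroxylated at C11 by the N-sulfonyloxaziridine, so that the C19–C23 bond, the C11–O bond and three stereocentres arise in one operation. The closest known reaction types are the tandem conjugate addition/enolate hydroxylation with N-sulfonyloxaziridines and the base-mediated Michael lactonisation of malonate esters of γ-hydroxy enoates; new here is the simple ester enolate, whose closure is a 5-(enolendo)-exo-trig process of the kind that operates in Dieckmann closures of α-acyloxy esters to tetronic acids and in aldol closures of α-acyloxy ketones to butenolides. The γ-butyrolactone is the only ring closed, and it closes 5-exo-trig. C19 is controlled by C20, because the nucleophile hangs from O21 and the cis double bond held in the seven-membered ring can be reached only on the face syn to O21, which gives the cis fusion; C23 should take its methyl group on the convex face away from the quaternary C11, which is also the more stable epimer and so remains correctable by base equilibration; C11 is oxidised on the enolate face opposite the new C19–C23 bond. The step needs enolisation of the propanoate in preference to γ-deprotonation at C20, and hydroxylation at C11 before any proton transfer to C23; inverse addition, only a slight excess of base, low temperature and the inertness of the acetal, the alkyl chloride and the saturated ring carbons should secure this.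

**Step 11**
Reactants: 17 chloro bis-lactone
Product: 18 azido bis-lactone (4-azidobutyl in place of 4-chlorobutyl)
Conditions: NaN3, NaI (cat.), DMF, 60 °C
Reagents that add atoms: sodium azide, [Na+].[N-]=[N+]=[N-]
Why: SN2 displacement of the primary chloride by azide, with no competing electrophile of similar reactivity.

**Step 12**
Reactants: 18 azido bis-lactone
Product: 20 bridged eleven-membered lactam with 13-ethoxy-pyrrolidinone ring and free C4 hydroxyl, via primary amine 19 (not isolated)
Conditions: PMe3, THF–H2O, rt; then AcOH, MeCN, 0.002 M, 60 °C; then CSA (cat.), EtOH, rt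
Reagents that add atoms: none
Why: Staudinger reduction frees the amine, which opens the strained α-hydroxy seven-membered lactone at C10 (O→N acyl transfer, ring expansion to the eleven-membered lactam with release of the C4 hydroxyl) and closes onto the acetal carbon C13 as an N-acyl N,O-acetal in whichever order the bonds form, since acylation from a C13-bound nitrogen is a five-membered lactamisation and any attack on C22 is reversible.

**Step 13**
Reactants: 20 hydroxy lactam
Product: 21 keto lactam (C4 ketone)
Conditions: DMP, CH2Cl2, rt
Reagents that add atoms: none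
Why: Dess–Martin oxidation of the only secondary alcohol under non-basic conditions that spare the tertiary hydroxyl, the N,O-acetal and the base-sensitive β-acyloxy ketone that is formed.

**Step 14**
Reactants: 22 3-methylfuran-2(5H)-one
Product: 23 3-methyl-2-(triisopropylsilyloxy)furan
Conditions: TIPSOTf, Et3N, CH2Cl2, 0 °C
Reagents that add atoms: triisopropylsilyl trifluoromethanesulfonate, CC(C)[Si](OS(=O)(=O)C(F)(F)F)(C(C)C)C(C)C
Why: O-silylation of the butenolide dienolate formed with Et3N gives the 2-silyloxyfuran.

**Step 15**
Reactants: 21 keto lactam; 23 silyloxyfuran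
Product: 25 butenolide adduct (3-methyl-5H-furan-2-on-5-yl group on C13), via N-acyliminium triflate 24 (not isolated)
Conditions: TIPSOTf (10 mol%), CH2Cl2, −78 °C
Reagents that add atoms: none
Why: vinylogous Mannich (Mukaiyama-type) addition, in which the silyl triflate ionises the N,O-acetal, the furan adds through C5 to C13 on the face opposite the C19 arm of the eleven-membered bridge (cis to the C11 hydroxyl), and the threo (syn N/O) preference of silyloxyfuran additions to five-membered N-acyliminium ions sets C14.

**Step 16**
Reactants: 25 butenolide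
Product: 26 CNP0221273.1 (target)
Conditions: H2 (1 atm), Pd/C, EtOAc, rt
Reagents that add atoms: none
Why: heterogeneous hydrogenation of the butenolide from the face opposite the C13 substituent places the methyl group cis to it (C16), while ketone, lactam and lactones are untouched.

**Compound list**
1 | (4S)-4-benzyl-3-butanoyl-1,3-oxazolidin-2-one | CCCC(=O)N1[C@@H](Cc2ccccc2)COC1=O | starting material
2 | acrolein | C=CC=O | starting material
3 | (4S)-4-benzyl-3-[(2S,3R)-2-ethyl-3-hydroxypent-4-enoyl]-1,3-oxazolidin-2-one | C=C[C@@H](O)[C@H](CC)C(=O)N1[C@@H](Cc2ccccc2)COC1=O | intermediate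
4 | (2S,3R)-2-ethyl-3-hydroxy-N-methoxy-N-methylpent-4-enamide | C=C[C@@H](O)[C@H](CC)C(=O)N(C)OC | intermediate
5 | (3R,4S)-9-chloro-4-ethyl-3-hydroxynon-1-en-5-one | C=C[C@@H](O)[C@H](CC)C(=O)CCCCCl | intermediate
6 | propanal | CCC=O | starting material
7 | (3R,4R,5R)-9-chloro-4-ethyl-5-hydroxynon-1-en-3-yl propanoate | C=C[C@@H](OC(=O)CC)[C@H](CC)[C@H](O)CCCCCl | intermediate
8 | diethyl malonate | CCOC(=O)CC(=O)OCC | starting material
9 | 2-bromo-1,1-diethoxyethane | CCOC(CBr)OCC | starting material
10 | diethyl 2-(2,2-diethoxyethyl)propanedioate | CCOC(=O)C(CC(OCC)OCC)C(=O)OCC | intermediate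
11 | 2-(2,2-diethoxyethyl)propanedioic acid | OC(=O)C(CC(OCC)OCC)C(=O)O | intermediate
12 | 4,4-diethoxy-2-methylidenebutanoic acid | C=C(CC(OCC)OCC)C(=O)O | intermediate
13 | (3R,4R,5R)-9-chloro-4-ethyl-3-(propanoyloxy)non-1-en-5-yl 4,4-diethoxy-2-methylidenebutanoate | C=C[C@@H](OC(=O)CC)[C@H](CC)[C@H](OC(=O)C(=C)CC(OCC)OCC)CCCCCl | intermediate
14 | seven-membered unsaturated lactone: 7-(4-chlorobutyl)-3-(2,2-diethoxyethyl)-6-ethyl-2-oxo-2,5,6,7-tetrahydrooxepin-5-yl propanoate, 5,6-trans, 6,7-trans | CC[C@@H]1[C@@H](CCCCCl)OC(=O)C(CC(OCC)OCC)=C[C@H]1OC(=O)CC | intermediate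
15 | potassium enolate of the propanoate of 14 | CC[C@@H]1[C@@H](CCCCCl)OC(=O)C(CC(OCC)OCC)=C[C@H]1OC([O-])=CC.[K+] | intermediate
16 | potassium enolate (C10/C11) of the cis-fused bicyclic bis-lactone | CC[C@@H]1[C@@H](CCCCCl)OC([O-])=C(CC(OCC)OCC)[C@@H]2[C@H]1OC(=O)[C@H]2C.[K+] | intermediate
17 | cis-fused bis-lactone with C11–OH, C11–CH2CH(OEt)2, C3 ethyl, C4 4-chlorobutyl, C23 methyl (C3, C11, C19, C20, C23 as in the target) | CC[C@@H]1[C@@H](CCCCCl)OC(=O)[C@@](O)(CC(OCC)OCC)[C@@H]2[C@H]1OC(=O)[C@H]2C | intermediate
18 | azide corresponding to 17 (4-azidobutyl on C4) | CC[C@@H]1[C@@H](CCCCN=[N+]=[N-])OC(=O)[C@@](O)(CC(OCC)OCC)[C@@H]2[C@H]1OC(=O)[C@H]2C | intermediate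
19 | primary amine corresponding to 18 | CC[C@@H]1[C@@H](CCCCN)OC(=O)[C@@](O)(CC(OCC)OCC)[C@@H]2[C@H]1OC(=O)[C@H]2C | intermediate
20 | bridged eleven-membered lactam with 13-ethoxy-pyrrolidin-2-one ring, C11–OH, C4–OH and fused γ-lactone | CC[C@@H]1[C@H](O)CCCCN2C(=O)[C@@](O)(C[C@H]2OCC)[C@@H]2[C@H]1OC(=O)[C@H]2C | intermediate
21 | C4 ketone corresponding to 20 | CC[C@@H]1C(=O)CCCCN2C(=O)[C@@](O)(C[C@H]2OCC)[C@@H]2[C@H]1OC(=O)[C@H]2C | intermediate
22 | 3-methylfuran-2(5H)-one | CC1=CCOC1=O | starting material
23 | 3-methyl-2-(triisopropylsilyloxy)furan | Cc1ccoc1O[Si](C(C)C)(C(C)C)C(C)C | intermediate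
24 | bridgehead N-acyliminium triflate (N9=C13) derived from 21 | CC[C@@H]1C(=O)CCCC[N+]2=CC[C@](O)(C2=O)[C@@H]2[C@H]1OC(=O)[C@H]2C.[O-]S(=O)(=O)C(F)(F)F | intermediate
25 | butenolide adduct: target skeleton with C15=C16 double bond in the side lactone | CC[C@@H]1C(=O)CCCCN2C(=O)[C@@](O)(C[C@H]2[C@@H]2C=C(C)C(=O)O2)[C@@H]2[C@H]1OC(=O)[C@H]2C | intermediate
26 | CNP0221273.1 | CC[C@@H]1C(=O)CCCCN2C(=O)[C@@](O)(C[C@H]2[C@@H]2C[C@H](C)C(=O)O2)[C@@H]2[C@H]1OC(=O)[C@H]2C | target

**Step count and risks**
Total step count: 16. Longest linear sequence: 12 steps (steps 1–4, 8–13, 15, 16).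

Steps most likely to fail:

1. Step 10 (proposed new method). The enolendo ring closure may be slower than proton exchange among the enolates or than γ-deprotonation at C20, so the oxidant would meet the wrong enolate or uncyclised material. The fallback sets out from 14 and comes back at 17, using known reactions only. Lipase-catalysed butanolysis of the propanoate (Candida antarctica lipase B, n-BuOH, MTBE) gives the allylic alcohol F1. Esterification with 2-(benzenesulfonyl)propanoic acid (DCC, DMAP) gives the α-sulfonyl ester F2. Epoxidation of the electron-poor double bond on the face anti to the C20 ester (mCPBA, radical inhibitor, 1,2-dichloroethane, 80 °C) gives the epoxy lactone F3. Cs2CO3 in MeCN then lets the sulfonyl-stabilised carbanion open the epoxide at C19 with inversion (5-exo-tet); this forms the C19–C23 bond syn to O21 and frees the C11 hydroxyl in the target configuration, giving the α-sulfonyl bis-lactone F4. Reductive desulfonylation (Al/Hg, wet THF) and DBU equilibration of C23 return 17.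

2. Step 12. Intermolecular acylation and oligomerisation may outrun the closure of the eleven-membered ring, or the amine may be held up by reversible opening of the γ-lactone. The fallback sets out from 18 and comes back at 20. Mild acetal hydrolysis (LiBF4, wet MeCN) gives the azido aldehyde F5. PPh3 in toluene at high dilution (Staudinger reaction, then intramolecular aza-Wittig reaction) closes the macrocyclic imine F6 irreversibly. EtOH with catalytic CSA then adds to the imine, and the N,O-acetal nitrogen acylates itself on C10 through a five-membered transition state to give 20.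

3. Step 9. Metathesis of the 1,1-disubstituted electron-poor alkene with the deactivated allylic-ester alkene may be sluggish, leading to dimerisation or catalyst decay before ring closure. The fallback sets out from 7 and comes back at 14. Triethyl phosphonoacetate is alkylated with 9 (NaH, DMF) to the phosphonate ester F7, which is saponified (LiOH) to the phosphono acid F8. Esterification of 7 with this acid (DCC, DMAP) gives the phosphonoacetate F9. Ozonolysis of the vinyl group (O3, then Me2S) gives the aldehyde F10, and intramolecular Horner–Wadsworth–Emmons olefination (LiCl, i-Pr2NEt, MeCN, high dilution) closes the same lactone 14.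

**Further compounds**
F1 | step 10 | allylic alcohol (14 without the propanoyl group) | CC[C@@H]1[C@@H](CCCCCl)OC(=O)C(CC(OCC)OCC)=C[C@H]1O
F2 | step 10 | 2-(benzenesulfonyl)propanoate ester of F1 | CC[C@@H]1[C@@H](CCCCCl)OC(=O)C(CC(OCC)OCC)=C[C@H]1OC(=O)C(C)S(=O)(=O)c1ccccc1
F3 | step 10 | C11–C19 epoxy lactone, epoxide anti to O21 | CC[C@@H]1[C@@H](CCCCCl)OC(=O)[C@]2(CC(OCC)OCC)O[C@@H]2[C@H]1OC(=O)C(C)S(=O)(=O)c1ccccc1
F4 | step 10 | 17 with a benzenesulfonyl group on C23 | CC[C@@H]1[C@@H](CCCCCl)OC(=O)[C@@](O)(CC(OCC)OCC)[C@@H]2[C@H]1OC(=O)C2(C)S(=O)(=O)c1ccccc1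
F5 | step 12 | azido aldehyde (18 with C13 as CHO) | CC[C@@H]1[C@@H](CCCCN=[N+]=[N-])OC(=O)[C@@](O)(CC=O)[C@@H]2[C@H]1OC(=O)[C@H]2C
F6 | step 12 | macrocyclic imine N9=C13 (seven-membered lactone intact) | CC[C@@H]1[C@H]3CCCCN=CC[C@](O)(C(=O)O3)[C@@H]2[C@H]1OC(=O)[C@H]2C
F7 | step 9 | ethyl 2-(diethoxyphosphoryl)-4,4-diethoxybutanoate | CCOC(=O)C(CC(OCC)OCC)P(=O)(OCC)OCC
F8 | step 9 | 2-(diethoxyphosphoryl)-4,4-diethoxybutanoic acid | OC(=O)C(CC(OCC)OCC)P(=O)(OCC)OCC
F9 | step 9 | ester of 7 (C4–OH) with F8 | C=C[C@@H](OC(=O)CC)[C@H](CC)[C@H](OC(=O)C(CC(OCC)OCC)P(=O)(OCC)OCC)CCCCCl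
F10 | step 9 | aldehyde from ozonolysis of F9 (C19 as CHO) | O=C[C@@H](OC(=O)CC)[C@H](CC)[C@H](OC(=O)C(CC(OCC)OCC)P(=O)(OCC)OCC)CCCCCl
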